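The cyclobutane C8–C9–C14–C15, fused to ring B (C5–C10) along C8–C9 and to the cyclopentane along C9–C14, is the [2+2] adduct of an alkene C8=C15 and an enone C9=C14. Ring B of sclareol is therefore cut at C8–C9 by ozonolysis and closed again by an intramolecular enone–alkene photocycloaddition that forms C8–C9 and C14–C15, two rings and the stereocentres C8, C9 and C14 in one operation. The precursor is an 8,9-seco-labdane: ring A carries at C10 a cyclopent-2-enone (C9=C14, C13=O) and at C5 the chain C6(OAc)–C7(OTBS)–C8(Me)=C15H2, so the 6β-acetoxy group is already in place.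

Key step: step 15

Remark: labdane numbers are kept by position, so C14 of the enone is the former C16 methyl carbon of sclareol, C15 is the Wittig carbon and C16 is the carbon added at C13 at the end; α/β refer to the ring-B-closed drawing, and the photoadduct is the straight (fused) adduct.

Step 1
Reactants: 1 sclareol
Product: 4 8α-hydroxy-14,15-dinorlabdan-13-one, via tetraol 2 (not isolated), via hydroxy aldehyde 3 (not isolated)
Conditions: OsO4 (cat.), NaIO4, THF/H2O, rt
Reagents that add atoms: none
Why: Lemieux–Johnson cleavage of the vinyl group and periodate cleavage of the resulting tertiary alpha-hydroxy aldehyde remove C15 and C14 and leave the C13 methyl ketone, while the saturated decalin and the C8 alcohol are inert.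

Step 2
Reactants: 4 8α-hydroxy-14,15-dinorlabdan-13-one
Product: 6 13,13-ethylenedioxy-14,15-dinorlabd-8-ene, via hydroxy dioxolane 5 (not isolated)
Conditions: ethylene glycol, TsOH·H2O (cat.), toluene, reflux, Dean–Stark
Reagents that add atoms: ethylene glycol, OCCO
Why: acid-catalysed ketalisation protects C13, and under the same equilibrating conditions E1 dehydration of the tertiary C8 alcohol should converge on the thermodynamically preferred tetrasubstituted C8=C9 alkene, the ketal keeping the carbonyl oxygen from trapping the C8 cation as a cyclic enol ether.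

Step 3
Reactants: 6 13,13-ethylenedioxy-14,15-dinorlabd-8-ene
Product: 7 13,13-ethylenedioxy-14,15-dinorlabd-8-en-7-one
Conditions: CrO3, 3,5-dimethylpyrazole, CH2Cl2, −20 °C
Reagents that add atoms: chromium trioxide, O=[Cr](=O)=O
Why: allylic oxidation with the CrO3–3,5-dimethylpyrazole complex should convert the ring methylene C7, whose axial C–H bond is aligned with the alkene, into the enone carbonyl, the other allylic methylene C11 being screened by C1 and the quaternary C10.

Step 4
Reactants: 7 13,13-ethylenedioxy-14,15-dinorlabd-8-en-7-one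
Product: 9 7-(tert-butyldimethylsilyloxy)-13,13-ethylenedioxy-14,15-dinorlabda-6,8-diene, via lithium dienolate 8 (not isolated)
Conditions: LiN(iPr)2, THF, −78 °C; then TBSOTf, −78 → 0 °C
Reagents that add atoms: tert-butyldimethylsilyl trifluoromethanesulfonate, CC(C)(C)[Si](C)(C)OS(=O)(=O)C(F)(F)F
Why: kinetic deprotonation of the enone at the alpha' carbon C6 and O-silylation give the cross-conjugated silyl dienol ether (silyl enol ether formation), the ketal leaving no other acidic site.

Step 5
Reactants: 9 7-(tert-butyldimethylsilyloxy)-13,13-ethylenedioxy-14,15-dinorlabda-6,8-diene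
Product: 11 7β-(tert-butyldimethylsilyloxy)-13,13-ethylenedioxy-14,15-dinorlabd-8-en-6α-ol, via alkylborane 10 (not isolated)
Conditions: BH3·THF, THF, 0 °C → rt; then NaOH, H2O2, 0 °C
Reagents that add atoms: hydrogen peroxide, OO
Why: hydroboration–oxidation of the enol ether double bond puts boron on C6 (beta to oxygen) and hydrogen on C7 from the α face, the β face being covered by the axial methyls on C4 and C10, so C7 becomes 7β-OTBS and C6 a 6α-alcohol, which amounts to a 1,2-transposition of the oxygen pattern while the tetrasubstituted alkene reacts far more slowly.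

Step 6
Reactants: 11 7β-(tert-butyldimethylsilyloxy)-13,13-ethylenedioxy-14,15-dinorlabd-8-en-6α-ol
Product: 12 7β-(tert-butyldimethylsilyloxy)-13,13-ethylenedioxy-14,15-dinorlabd-8-en-6-one
Conditions: Dess–Martin periodinane, NaHCO3, CH2Cl2, 0 °C → rt
Reagents that add atoms: none
Why: Dess–Martin oxidation of the secondary alcohol under buffered, non-enolising conditions gives the C6 ketone without epimerising C5 or C7 and without touching ketal or silyl ether.

Step 7
Reactants: 12 7β-(tert-butyldimethylsilyloxy)-13,13-ethylenedioxy-14,15-dinorlabd-8-en-6-one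
Product: 13 7β-(tert-butyldimethylsilyloxy)-13,13-ethylenedioxy-14,15-dinorlabd-8-en-6β-ol
Conditions: NaBH4, CeCl3·7H2O, MeOH, −20 °C
Reagents that add atoms: none
Why: in this Luche-type borohydride reduction hydride reaches the C6 carbonyl only from the α face, because the β face is blocked by the axial methyls on C4 and C10, which sets C6 as the axial 6β-alcohol of the target, and CeCl3 suppresses enolisation of the alpha-silyloxy ketone.

Step 8
Reactants: 13 7β-(tert-butyldimethylsilyloxy)-13,13-ethylenedioxy-14,15-dinorlabd-8-en-6β-ol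
Product: 14 7β-(tert-butyldimethylsilyloxy)-6β-(triethylsilyloxy)-13,13-ethylenedioxy-14,15-dinorlabd-8-ene
Conditions: TESOTf, 2,6-lutidine, CH2Cl2, 0 °C
Reagents that add atoms: triethylsilyl trifluoromethanesulfonate, CC[Si](CC)(CC)OS(=O)(=O)C(F)(F)F
Why: silylation with a silyl triflate is strong enough for the hindered axial alcohol, and the TES ether keeps O6 from adding to C9 in the later base step while remaining removable beside the TBS ether.

Step 9
Reactants: 14 7β-(tert-butyldimethylsilyloxy)-6β-(triethylsilyloxy)-13,13-ethylenedioxy-14,15-dinorlabd-8-ene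
Product: 16 8,9-seco-diketone (C8 methyl ketone; C9 ketone; 6-OTES; 7-OTBS; C13 dioxolane), via primary ozonide 15 (not isolated)
Conditions: O3, CH2Cl2, −78 °C; then Me2S, −78 °C → rt
Reagents that add atoms: ozone, [O-][O+]=O
Why: ozonolysis with reductive work-up cleaves the only alkene, the electron-rich tetrasubstituted C8=C9 bond, into the C8 methyl ketone and the C9 ketone, which opens ring B without touching C5, C6, C7 or C10.

Step 10
Reactants: 16 8,9-seco-diketone; 17 methyltriphenylphosphonium bromide
Product: 18 8,9-seco-ketone alkene (C8(CH3)=C15H2; C9 ketone; 6-OTES; 7-OTBS; C13 dioxolane)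
Conditions: 17, KN(SiMe3)2, THF, −78 → 0 °C
Reagents that add atoms: methyltriphenylphosphonium bromide 17, C[P+](c1ccccc1)(c1ccccc1)c1ccccc1.[Br-]
Why: Wittig methylenation should take place only at the C8 methyl ketone, because the C9 ketone is flanked by the quaternary C10 and C13 is masked as the ketal, and the low temperature limits enolisation at C7.

Step 11
Reactants: 18 8,9-seco-ketone alkene
Product: 19 1,4-diketone (C9 ketone; C13 methyl ketone; C8(CH3)=C15H2; 6-OTES; 7-OTBS)
Conditions: PPTS, acetone/H2O, 45 °C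
Reagents that add atoms: water, O
Why: mild acid-catalysed ketal hydrolysis (transketalisation in wet acetone) frees the C13 ketone under conditions that the TBS ether and the hindered secondary TES ether should tolerate.

Step 12
Reactants: 19 1,4-diketone
Product: 21 cyclopentenone (C9=C14; C13=O; 6-OTES; 7-OTBS; C8(CH3)=C15H2), via aldol 20 (not isolated)
Conditions: KOtBu, tBuOH/THF, 0 °C → rt
Reagents that add atoms: none
Why: intramolecular aldol condensation of the 1,4-diketone, in which the methyl enolate of the C13 ketone adds to the C9 carbonyl to close the five-membered ring and E1cB dehydration gives the 3-substituted cyclopent-2-enone, is the only ring closure open to this diketone, and tert-butoxide does not attack the silyl ethers.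

Step 13
Reactants: 21 cyclopentenone
Product: 22 6-alcohol (C6–OH; 7-OTBS; cyclopentenone; C8(CH3)=C15H2)
Conditions: HF·pyridine, pyridine, THF, 0 °C
Reagents that add atoms: none
Why: buffered fluoride cleaves the TES ether much faster than the TBS ether (selective desilylation), and the mildly acidic medium gives no alkoxide that could add to the enone.

Step 14
Reactants: 22 6-alcohol
Product: 23 6-acetate (photosubstrate: C6–OAc; 7-OTBS; cyclopentenone C9=C14; C8(CH3)=C15H2)
Conditions: Ac2O, DMAP, Et3N, CH2Cl2, rt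
Reagents that add atoms: acetic anhydride, CC(=O)OC(C)=O
Why: DMAP-catalysed acetylation is done here, in the open chain, because after ring closure the same 6β-hydroxyl would sit among three axial methyl groups and resist acylation.

Step 15
Reactants: 23 6-acetate (photosubstrate)
Product: 24 tetracyclic 13-ketone (6β-OAc; 7β-OTBS; 8β-methyl; cyclobutane C8–C9–C14–C15 on the α face of ring B; cis-fused cyclopentanone)
Conditions: hν (350–366 nm, Pyrex), degassed CH2Cl2 (0.005 M), 0 °C
Reagents that add atoms: none
Why: Excitation of the cyclopentenone near 350 nm and intersystem crossing give the triplet enone, which bonds C9 to C8 (or, less likely, C14 to C15 first) to a triplet 1,4-biradical that closes the second bond after spin inversion; this is the known intramolecular enone–alkene [2+2] photocycloaddition of 3-alkenylcyclopent-2-enones, here in the straight (fused) mode and with a four-atom tether. Ring B closes 6-exo-trig by attack of C9 on the inner alkene carbon C8, and the cyclobutane closes by recombination of the C14 and C15 radical centres. C9 is controlled by conformation: allylic 1,2-strain about C9–C10 turns the ring methylene C11 towards the small C10 methyl and the vinylic C14–H towards C5, so the equatorial chain on C5 reaches only the enone face on which C14 ends up α, trans to the C10 methyl. C14 is controlled by ring strain, since a four-membered ring can only be cis-fused to the cyclopentanone, and C8 by the tether, which must deliver C15 to the face of ring B that already carries C14 and so leaves the C8 methyl β. The step needs straight over crossed regioselectivity, secured by the tether length (the crossed mode would demand a bridged bicyclo[4.1.1]octane), facial selectivity at C9, secured as described with the trans-diequatorial arms on the ring A chair holding C8 next to C9, and chemoselectivity, secured because only the enone absorbs at this wavelength while acetate and silyl ether are transparent.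

Step 16
Reactants: 24 tetracyclic 13-ketone
Product: 25 13-methylene tetracycle (C13=C16H2; 6β-OAc; 7β-OTBS)
Conditions: Zn, CH2Br2, TiCl4, THF/CH2Cl2, 0 °C → rt
Reagents that add atoms: dibromomethane, BrCBr
Why: Takai–Lombardo methylenation is non-basic, so the acetate, the silyl ether and the ring-fusion centre C14 next to the carbonyl are safe, and C13 is the only ketone present.

Step 17
Reactants: 25 13-methylene tetracycle
Product: 27 tertiary 13-alcohol (13-OH cis to H-14; 13-methyl on the cyclobutane side; 6β-OAc; 7β-OTBS), via hydroperoxide 26 (not isolated)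
Conditions: Mn(dpm)3 (cat.), PhSiH3, O2 (1 atm), iPrOH/CH2Cl2, 0 °C → rt; then PPh3
Reagents that add atoms: dioxygen, O=O
Why: in this Mukaiyama hydration hydrogen-atom transfer to the exocyclic alkene gives the tertiary C13 radical, which O2 should capture on the convex face of the bicyclo[3.2.0]heptane because the concave face is blocked by C15H2, so the hydroxyl ends up cis to H-14 and the new methyl C16 points to the cyclobutane, and capture by O2 is far faster than ring opening of the cyclobutylcarbinyl radical.

Step 18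
Reactants: 27 tertiary 13-alcohol
Product: 28 7β,13-diol 6β-acetate
Conditions: HF·pyridine, pyridine, THF, 0 °C → rt
Reagents that add atoms: none
Why: fluoride-mediated desilylation in a buffered, slightly acidic medium removes the TBS group without the alkoxide that would let the acetyl group move from O6 to the cis O7 and without ionising the tertiary alcohol next to the cyclobutane.

Step 19
Reactants: 28 7β,13-diol 6β-acetate
Product: 29 CNP0330581.1 (target)
Conditions: Dess–Martin periodinane, NaHCO3, CH2Cl2, 0 °C → rt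
Reagents that add atoms: none
Why: Dess–Martin oxidation converts the only secondary alcohol (C7) into the ketone under buffered conditions that neither touch the tertiary C13 alcohol nor epimerise the base-sensitive axial 6β-acetoxy ketone.

Compound list
1 | sclareol, (13R)-labd-14-ene-8α,13-diol | C1C[C@@](C)(O)[C@H](CC[C@@](C)(O)C=C)[C@@]2(C)CCCC(C)(C)[C@H]12 | starting material
2 | (13R)-labdane-8α,13,14,15-tetraol (C14 epimers) | C1C[C@@](C)(O)[C@H](CC[C@@](C)(O)C(O)CO)[C@@]2(C)CCCC(C)(C)[C@H]12 | intermediate
3 | (13R)-8α,13-dihydroxy-15-norlabdan-14-al | C1C[C@@](C)(O)[C@H](CC[C@@](C)(O)C=O)[C@@]2(C)CCCC(C)(C)[C@H]12 | intermediate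
4 | 8α-hydroxy-14,15-dinorlabdan-13-one | C1C[C@@](C)(O)[C@H](CCC(C)=O)[C@@]2(C)CCCC(C)(C)[C@H]12 | intermediate
5 | 13,13-ethylenedioxy-14,15-dinorlabdan-8α-ol | C1C[C@@](C)(O)[C@H](CCC3(C)OCCO3)[C@@]2(C)CCCC(C)(C)[C@H]12 | intermediate
6 | 13,13-ethylenedioxy-14,15-dinorlabd-8-ene | C1CC(C)=C(CCC3(C)OCCO3)[C@@]2(C)CCCC(C)(C)[C@H]12 | intermediate
7 | 13,13-ethylenedioxy-14,15-dinorlabd-8-en-7-one | C1C(=O)C(C)=C(CCC3(C)OCCO3)[C@@]2(C)CCCC(C)(C)[C@H]12 | intermediate
8 | lithium 13,13-ethylenedioxy-14,15-dinorlabda-6,8-dien-7-olate | C1=C([O-])C(C)=C(CCC3(C)OCCO3)[C@@]2(C)CCCC(C)(C)[C@H]12.[Li+] | intermediate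
9 | 7-(tert-butyldimethylsilyloxy)-13,13-ethylenedioxy-14,15-dinorlabda-6,8-diene | C1=C(O[Si](C)(C)C(C)(C)C)C(C)=C(CCC3(C)OCCO3)[C@@]2(C)CCCC(C)(C)[C@H]12 | intermediate
10 | 6α-boryl-7β-(tert-butyldimethylsilyloxy)-13,13-ethylenedioxy-14,15-dinorlabd-8-ene | B[C@H]1[C@H](O[Si](C)(C)C(C)(C)C)C(C)=C(CCC3(C)OCCO3)[C@@]2(C)CCCC(C)(C)[C@H]12 | intermediate
11 | 7β-(tert-butyldimethylsilyloxy)-13,13-ethylenedioxy-14,15-dinorlabd-8-en-6α-ol | O[C@H]1[C@H](O[Si](C)(C)C(C)(C)C)C(C)=C(CCC3(C)OCCO3)[C@@]2(C)CCCC(C)(C)[C@H]12 | intermediate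
12 | 7β-(tert-butyldimethylsilyloxy)-13,13-ethylenedioxy-14,15-dinorlabd-8-en-6-one | O=C1[C@H](O[Si](C)(C)C(C)(C)C)C(C)=C(CCC3(C)OCCO3)[C@@]2(C)CCCC(C)(C)[C@H]12 | intermediate
13 | 7β-(tert-butyldimethylsilyloxy)-13,13-ethylenedioxy-14,15-dinorlabd-8-en-6β-ol | O[C@@H]1[C@H](O[Si](C)(C)C(C)(C)C)C(C)=C(CCC3(C)OCCO3)[C@@]2(C)CCCC(C)(C)[C@H]12 | intermediate
14 | 7β-(tert-butyldimethylsilyloxy)-6β-(triethylsilyloxy)-13,13-ethylenedioxy-14,15-dinorlabd-8-ene | CC[Si](CC)(CC)O[C@@H]1[C@H](O[Si](C)(C)C(C)(C)C)C(C)=C(CCC3(C)OCCO3)[C@@]2(C)CCCC(C)(C)[C@H]12 | intermediate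
15 | primary ozonide of 14 (1,2,3-trioxolane across C8–C9 on the α face) | CC[Si](CC)(CC)O[C@@H]1[C@H](O[Si](C)(C)C(C)(C)C)[C@@]4(C)OOO[C@@]4(CCC3(C)OCCO3)[C@@]2(C)CCCC(C)(C)[C@H]12 | intermediate
16 | 8,9-seco-diketone: ring A with the C5 chain C6(OTES)–C7(OTBS)–C8(=O)CH3 and the C10 chain C9(=O)–C11H2–C12H2–C13(dioxolane)CH3; C5, C6, C7, C10 as in 14 | CC(=O)[C@@H](O[Si](C)(C)C(C)(C)C)[C@@H](O[Si](CC)(CC)CC)[C@H]1C(C)(C)CCC[C@]1(C)C(=O)CCC2(C)OCCO2 | intermediate
17 | methyltriphenylphosphonium bromide | C[P+](c1ccccc1)(c1ccccc1)c1ccccc1.[Br-] | starting material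
18 | 8,9-seco-ketone alkene: as 16 with C8(CH3)=C15H2 in place of the C8 ketone | C=C(C)[C@@H](O[Si](C)(C)C(C)(C)C)[C@@H](O[Si](CC)(CC)CC)[C@H]1C(C)(C)CCC[C@]1(C)C(=O)CCC2(C)OCCO2 | intermediate
19 | 1,4-diketone: as 18 with the free C13 methyl ketone | C=C(C)[C@@H](O[Si](C)(C)C(C)(C)C)[C@@H](O[Si](CC)(CC)CC)[C@H]1C(C)(C)CCC[C@]1(C)C(=O)CCC(C)=O | intermediate
20 | aldol: 3-hydroxycyclopentanone on C10 (C9–OH, C13=O; C9 epimers) | C=C(C)[C@@H](O[Si](C)(C)C(C)(C)C)[C@@H](O[Si](CC)(CC)CC)[C@H]1C(C)(C)CCC[C@]1(C)C1(O)CC(=O)CC1 | intermediate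
21 | cyclopentenone: 3-substituted cyclopent-2-enone on C10 (C9=C14, C13=O), 6-OTES, 7-OTBS, C8(CH3)=C15H2 | C=C(C)[C@@H](O[Si](C)(C)C(C)(C)C)[C@@H](O[Si](CC)(CC)CC)[C@H]1C(C)(C)CCC[C@]1(C)C1=CC(=O)CC1 | intermediate
22 | 6-alcohol: as 21 with free C6–OH | C=C(C)[C@@H](O[Si](C)(C)C(C)(C)C)[C@@H](O)[C@H]1C(C)(C)CCC[C@]1(C)C1=CC(=O)CC1 | intermediate
23 | 6-acetate (photosubstrate): as 21 with C6–OAc | C=C(C)[C@@H](O[Si](C)(C)C(C)(C)C)[C@@H](OC(C)=O)[C@H]1C(C)(C)CCC[C@]1(C)C1=CC(=O)CC1 | intermediate
24 | tetracyclic 13-ketone: 6β-OAc, 7β-OTBS, 8β-methyl, cyclobutane C8–C9–C14–C15 on the α face of ring B, cis-fused cyclopentanone with C11 β on C9 | CC(=O)O[C@@H]1[C@H](O[Si](C)(C)C(C)(C)C)[C@@]2(C)C[C@H]3[C@@]2(CCC3=O)[C@@]2(C)CCCC(C)(C)[C@H]12 | intermediate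
25 | 13-methylene tetracycle: as 24 with C13=C16H2 | CC(=O)O[C@@H]1[C@H](O[Si](C)(C)C(C)(C)C)[C@@]2(C)C[C@H]3[C@@]2(CCC3=C)[C@@]2(C)CCCC(C)(C)[C@H]12 | intermediate
26 | 13-hydroperoxide: as 27 with OOH in place of OH | CC(=O)O[C@@H]1[C@H](O[Si](C)(C)C(C)(C)C)[C@@]2(C)C[C@H]3[C@@]2(CC[C@]3(C)OO)[C@@]2(C)CCCC(C)(C)[C@H]12 | intermediate
27 | tertiary 13-alcohol: 13-OH cis to H-14, 13-methyl on the cyclobutane side, 6β-OAc, 7β-OTBS | CC(=O)O[C@@H]1[C@H](O[Si](C)(C)C(C)(C)C)[C@@]2(C)C[C@H]3[C@@]2(CC[C@]3(C)O)[C@@]2(C)CCCC(C)(C)[C@H]12 | intermediate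
28 | 7β,13-diol 6β-acetate | CC(=O)O[C@@H]1[C@H](O)[C@@]2(C)C[C@H]3[C@@]2(CC[C@]3(C)O)[C@@]2(C)CCCC(C)(C)[C@H]12 | intermediate
29 | CNP0330581.1: 6β-acetoxy-13-hydroxy-7-ketone | CC(=O)O[C@@H]1C(=O)[C@@]2(C)C[C@H]3[C@@]2(CC[C@]3(C)O)[C@@]2(C)CCCC(C)(C)[C@H]12 | target

Total step count: 19. Longest linear sequence: 19 steps, all from sclareol.

Steps most likely to fail

Step 15. The excited enone may relax without closing the six-membered ring, may abstract the allylic hydrogen at C7, or may add to the wrong face of C9. The fallback replaces the photochemical closure by two ground-state closures and sets out from 23. mCPBA epoxidises the C8=C15 alkene (the enone is inert) to the epoxide F1, whose two C8 epimers both serve. Cp2TiCl (trivalent titanium, made from Cp2TiCl2 and Zn in THF) opens F1 to the tertiary C8 radical, which adds 6-exo to C9 of the enone and gives, after protonation of the titanium enolate, the tricyclic hydroxymethyl ketone F2. I2, PPh3 and imidazole convert the C15 alcohol into the iodide F3. LiN(SiMe3)2 under equilibrating conditions forms the C14 enolate, which closes the cyclobutane by intramolecular alkylation (4-exo-tet) and comes back to the route at 24.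

Step 17. Capture of O2 by the planar C13 radical may show low facial selectivity. The fallback sets out from 25. mCPBA, a bulkier oxidant, epoxidises the exocyclic alkene from the convex face to the spiro-epoxide F4. Phenylselenide ((PhSe)2, NaBH4, EtOH) opens it at the methylene carbon to the hydroxy selenide F5, and Bu3SnH with AIBN removes selenium to leave the C13 methyl group, which comes back to the route at 27.

Step 12. The aldol addition to the hindered C9 ketone may revert faster than it dehydrates, or the TES ether may be lost under base. The fallback sets out from 19. LiN(iPr)2 and Me3SiCl at −78 °C give the kinetic silyl enol ether F6 of the methyl ketone. TiCl4 at −78 °C then effects an intramolecular Mukaiyama aldol addition to C9 and gives the aldol 20, now isolated; dehydration with the Burgess reagent comes back to the route at 21.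

Further compounds
F1 | step 15 | 8,15-epoxide of 23 (both C8 epimers) | CC1(CO1)[C@@H](O[Si](C)(C)C(C)(C)C)[C@@H](OC(C)=O)[C@H]2C(C)(C)CCC[C@]2(C)C3=CC(=O)CC3
F2 | step 15 | tricyclic hydroxymethyl ketone: ring B closed at C8–C9, C8 with β-methyl and α-CH2OH (C15), spiro-cyclopentanone at C9 with C14 α, 6β-OAc, 7β-OTBS | CC(=O)O[C@@H]1[C@H](O[Si](C)(C)C(C)(C)C)[C@@](C)(CO)[C@@]2(CC(=O)CC2)[C@@]3(C)CCCC(C)(C)[C@H]13
F3 | step 15 | C15 iodide of F2 | CC(=O)O[C@@H]1[C@H](O[Si](C)(C)C(C)(C)C)[C@@](C)(CI)[C@@]2(CC(=O)CC2)[C@@]3(C)CCCC(C)(C)[C@H]13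
F4 | step 17 | 13,16-spiro-epoxide of 25 (oxygen on the convex face, cis to H-14) | CC(=O)O[C@@H]1[C@H](O[Si](C)(C)C(C)(C)C)[C@@]2(C)C[C@H]3[C@@]2(CC[C@@]34CO4)[C@@]2(C)CCCC(C)(C)[C@H]12
F5 | step 17 | 16-phenylselanyl derivative of 27 (hydroxy selenide) | CC(=O)O[C@@H]1[C@H](O[Si](C)(C)C(C)(C)C)[C@@]2(C)C[C@H]3[C@@]2(CC[C@]3(C[Se]c4ccccc4)O)[C@@]2(C)CCCC(C)(C)[C@H]12
F6 | step 12 | trimethylsilyl enol ether of the C13 methyl ketone of 19 | C=C(C)[C@@H](O[Si](C)(C)C(C)(C)C)[C@@H](O[Si](CC)(CC)CC)[C@H]1C(C)(C)CCC[C@]1(C)C(=O)CCC(=C)O[Si](C)(C)C
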